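**Plan**

- Numbering follows bicyclo[9.3.1]pentadecane: C1 and C11 are the bridgeheads, C2–C10 the nine-carbon bridge, C12–C14 the three-carbon bridge, C15 the CMe2 bridge; C18 is the carboxyl carbon on C12 and C20 the methylidene carbon on C4.
- Retrosynthesis cuts, in order: the lactone O–C10 bond, back to the 12-carboxylic acid with C10 as a plain CH2; the C3–C4 bond of the 12-membered ring (B-alkyl Suzuki macrocyclisation onto a 2-chloroalkene); the C10–C11 bond (B-alkyl Suzuki on an enol triflate); then C11–C12 (Dieckmann) and C1–C15 (iridium allylation) of the cyclohexene, and C5–C6 (Barbier) of the chain.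
- Forward: the cyclohexene is made first, the C6–C10 chain is joined at C11, the 12-membered ring is closed at C3–C4, and the butenolide is closed last by C–H lactonisation.
- Stereochemistry: C1 from the iridium–phosphoramidite catalyst, C6 from CBS reduction, the 7E alkene from commercial (E)-enynol 8, C10 from the bridged macrocycle in the key step.
- Enabling feature: C10 is the γ-CH2 of a cyclohexene-carboxylic acid and lies cis to C18 across the C11=C12 ring double bond, so one C10–H is 1,5 to the carboxyl oxygen; the C2–C10 bridge keeps C9 on one face of that ring.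

Key step: step 14

Assumption: in step 2 the (Ra,R,R)-ligand is taken to direct the nucleophile to the Si face of the allyl terminus; if the sense is the reverse, the (Sa,S,S)-ligand is used and nothing else changes.

**Route**

Step 1
Reactants: 1 methyl hex-5-enoate; 2 allyl methyl carbonate
Product: 3 methyl (5E)-7-[(methoxycarbonyl)oxy]hept-5-enoate
Conditions: second-generation Grubbs catalyst RuCl2(=CHPh)(PCy3)(H2IMes) (3 mol %), 2 (3 equiv), CH2Cl2, 40 °C
Reagents that add atoms: none
Why: Olefin cross-metathesis of two terminal alkenes should give the (E)-allylic carbonate, driven by excess 2 and loss of ethene, with both esters inert to the ruthenium carbene.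

Step 2
Reactants: 3 methyl (5E)-7-[(methoxycarbonyl)oxy]hept-5-enoate; 4 [(1-methoxy-2-methylprop-1-en-1-yl)oxy]trimethylsilane
Product: 5 dimethyl (3S)-3-ethenyl-2,2-dimethylheptanedioate
Conditions: [Ir(cod)Cl]2 (2 mol %), (Ra,R,R)-O,O′-(1,1′-binaphthalene-2,2′-diyl) N,N-bis(1-phenylethyl)phosphoramidite (4 mol %, activated with n-PrNH2), CsF (10 mol %), THF, 35 °C
Reagents that add atoms: none
Why: Iridium-catalysed branched-selective asymmetric allylic alkylation with a silyl ketene acetal as ester enolate should attack the substituted allyl terminus on its Si face under control of the cyclometalated phosphoramidite complex, which sets the future C1 as (S) next to the new quaternary carbon.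

Step 3
Reactants: 5 dimethyl (3S)-3-ethenyl-2,2-dimethylheptanedioate
Product: 6 methyl (4S)-4-ethenyl-3,3-dimethyl-2-oxocyclohexane-1-carboxylate
Conditions: KOtBu (1.2 equiv), THF, 0 °C to rt; then aq. HCl
Reagents that add atoms: none
Why: In this Dieckmann condensation only the CH2 next to the unhindered ester can enolise, it closes the six-membered ring onto the neopentyl ester, and deprotonation of the β-keto ester pulls the equilibrium over, while the non-acidic stereocentre stays.

Step 4
Reactants: 6 methyl (4S)-4-ethenyl-3,3-dimethyl-2-oxocyclohexane-1-carboxylate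
Product: 7 methyl (4S)-4-ethenyl-3,3-dimethyl-2-{[(trifluoromethyl)sulfonyl]oxy}cyclohex-1-ene-1-carboxylate
Conditions: Tf2O (1.2 equiv), iPr2NEt (1.5 equiv), CH2Cl2, −78 °C; aq. NaHCO3 work-up
Reagents that add atoms: triflic anhydride, O=S(=O)(OS(=O)(=O)C(F)(F)F)C(F)(F)F
Why: Enol triflate formation of a β-keto ester should be regiospecific because the ketone can enolise only toward the ester-bearing carbon, the other α-carbon being quaternary.

Step 5
Reactants: 8 (2E)-3-methylpent-2-en-4-yn-1-ol
Product: 9 (2E)-3-methylpenta-2,4-dien-1-ol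
Conditions: H2 (1 atm), Lindlar catalyst (Pd on CaCO3 poisoned with Pb(OAc)2), quinoline, EtOAc, rt
Reagents that add atoms: none
Why: Lindlar semihydrogenation should stop at the vinyl stage for the terminal alkyne and leave the trisubstituted (E)-alkene and its geometry untouched.

Step 6
Reactants: 9 (2E)-3-methylpenta-2,4-dien-1-ol
Product: 10 (2E)-3-methylpenta-2,4-dienal
Conditions: MnO2 (activated, 15 equiv), CH2Cl2, rt
Reagents that add atoms: none
Why: MnO2 oxidation is selective for allylic alcohols and should not isomerise the (E)-diene.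

Step 7
Reactants: 10 (2E)-3-methylpenta-2,4-dienal; 11 2,3-dichloroprop-1-ene
Product: 13 rac-(5E)-2-chloro-6-methylocta-1,5,7-trien-4-ol, via allylzinc chloride 12 (not isolated)
Conditions: Zn dust (2 equiv), 11 (1.5 equiv), THF/sat. aq. NH4Cl, rt
Reagents that add atoms: none
Why: In this aqueous Barbier allylation zinc inserts into the allylic but not the vinylic C–Cl bond of 11 and the allylzinc adds 1,2 to the dienal; the carbinol is formed racemic and is corrected in steps 8 and 9.

Step 8
Reactants: 13 rac-(5E)-2-chloro-6-methylocta-1,5,7-trien-4-ol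
Product: 14 (5E)-2-chloro-6-methylocta-1,5,7-trien-4-one
Conditions: MnO2 (15 equiv), CH2Cl2, rt
Reagents that add atoms: none
Why: MnO2 oxidation of the dienylic alcohol under neutral conditions should give the dienone without moving the β,γ-chloroalkene into conjugation.

Step 9
Reactants: 14 (5E)-2-chloro-6-methylocta-1,5,7-trien-4-one
Product: 15 (4S,5E)-2-chloro-6-methylocta-1,5,7-trien-4-ol
Conditions: (R)-2-methyl-CBS-oxazaborolidine (0.2 equiv), catecholborane (1.5 equiv), toluene, −78 °C; then MeOH, aq. NaOH work-up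
Reagents that add atoms: none
Why: In this Corey–Bakshi–Shibata reduction the dienyl group acts as the large substituent, so the (R)-oxazaborolidine–borane complex should deliver hydride to the Re face and give the (S)-alcohol (the future C6), and catecholborane at low temperature does not hydroborate the diene.

Step 10
Reactants: 15 (4S,5E)-2-chloro-6-methylocta-1,5,7-trien-4-ol
Product: 16 tert-butyl{[(4S,5E)-2-chloro-6-methylocta-1,5,7-trien-4-yl]oxy}dimethylsilane
Conditions: TBSCl, imidazole, DMF, rt
Reagents that add atoms: tert-butyldimethylsilyl chloride, CC(C)(C)[Si](C)(C)Cl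
Why: Silylation of the secondary alcohol protects it against the borane and the bases of the following steps without touching the stereocentre.

Step 11
Reactants: 16 tert-butyl{[(4S,5E)-2-chloro-6-methylocta-1,5,7-trien-4-yl]oxy}dimethylsilane; 7 methyl (4S)-4-ethenyl-3,3-dimethyl-2-{[(trifluoromethyl)sulfonyl]oxy}cyclohex-1-ene-1-carboxylate
Product: 18 methyl (4S)-2-[(3E,5S)-5-{[tert-butyl(dimethyl)silyl]oxy}-7-chloro-3-methylocta-3,7-dien-1-yl]-4-ethenyl-3,3-dimethylcyclohex-1-ene-1-carboxylate, via B-alkyl-9-BBN adduct 17 (not isolated)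
Conditions: 16 (1.15 equiv), 9-BBN (1.05 equiv), THF, 0 °C to rt; then 7 (1.0 equiv), PdCl2(dppf) (8 mol %), AsPh3 (8 mol %), Cs2CO3, DMF/THF/H2O, 50 °C
Reagents that add atoms: none
Why: In this B-alkyl Suzuki–Miyaura coupling 9-BBN should add only to the terminal CH2 of the diene (the trisubstituted alkene and the chloroalkene react far more slowly), PdCl2(dppf) should insert into the activated enol triflate but not the C–Cl bond, and all borane is consumed before 7 is added so that its vinyl group survives.

Step 12
Reactants: 18 methyl (4S)-2-[(3E,5S)-5-{[tert-butyl(dimethyl)silyl]oxy}-7-chloro-3-methylocta-3,7-dien-1-yl]-4-ethenyl-3,3-dimethylcyclohex-1-ene-1-carboxylate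
Product: 20 methyl (1R,6S,7E)-6-{[tert-butyl(dimethyl)silyl]oxy}-8,15,15-trimethyl-4-methylidenebicyclo[9.3.1]pentadeca-7,11-diene-12-carboxylate, via B-alkyl-9-BBN adduct 19 (not isolated)
Conditions: 9-BBN (1.2 equiv), THF, rt; then slow addition to Pd(OAc)2 (10 mol %), SPhos (20 mol %), K3PO4 (3 equiv), THF/H2O, 65 °C, 2 mM
Reagents that add atoms: none
Why: In this intramolecular B-alkyl Suzuki–Miyaura macrocyclisation 9-BBN should hydroborate the only monosubstituted alkene and the electron-rich Pd/SPhos catalyst should insert into the alkenyl chloride, so that the C3–C4 bond closes the 12-membered ring and delivers the exocyclic methylidene directly, with high dilution favouring ring closure.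

Step 13
Reactants: 20 methyl (1R,6S,7E)-6-{[tert-butyl(dimethyl)silyl]oxy}-8,15,15-trimethyl-4-methylidenebicyclo[9.3.1]pentadeca-7,11-diene-12-carboxylate
Product: 21 (1R,6S,7E)-6-{[tert-butyl(dimethyl)silyl]oxy}-8,15,15-trimethyl-4-methylidenebicyclo[9.3.1]pentadeca-7,11-diene-12-carboxylic acid
Conditions: LiOH·H2O (5 equiv), THF/MeOH/H2O, 50 °C; then 1 M HCl to pH 4, 0 °C
Reagents that add atoms: lithium hydroxide (its oxygen ends in the carboxyl group), [Li+].[OH-]
Why: Saponification of the methyl ester should leave the silyl ether and the three alkenes untouched.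

Step 14
Reactants: 21 (1R,6S,7E)-6-{[tert-butyl(dimethyl)silyl]oxy}-8,15,15-trimethyl-4-methylidenebicyclo[9.3.1]pentadeca-7,11-diene-12-carboxylic acid
Product: 23 (1R,6S,7E,10R)-6-{[tert-butyl(dimethyl)silyl]oxy}-10-hydroxy-8,15,15-trimethyl-4-methylidenebicyclo[9.3.1]pentadeca-7,11-diene-12-carboxylic acid 10-lactone, via copper carboxylate 22 (not isolated)
Conditions: Cu(OTf)2 (2.2 equiv), Li2CO3 (1.2 equiv), degassed MeCN, 390 nm LEDs, 25 °C
Reagents that add atoms: none
Why: Proposed new method: ligand-to-metal charge transfer in the carboxylate 22 of divalent copper should release the C18 acyloxyl radical, which sits on an sp2 carbon and so loses CO2 only slowly, and this radical should take the allylic C10–H by 1,5-hydrogen transfer through a six-membered transition state (O, C18, C12, C11, C10, H); the C10 radical is then captured by a second Cu(OTf)2 and the O–C10 bond forms by reductive elimination from an alkyl complex of trivalent copper or by collapse of the cation. The closest known reaction type is the copper- or light-mediated γ-C(sp3)–H lactonisation of 2-alkylbenzoic acids to phthalides through aroyloxyl radicals, together with Kharasch–Sosnovsky allylic acyloxylation, with the arene replaced here by the C11=C12 ring alkene. The butenolide (O, C18, C12, C11, C10) closes in a 5-exo-tet mode at C10, the only ring size open to the carboxylate because bonding at the other allyl terminus C12 would give an α-lactone. The new stereocentre C10 is set by the substrate: the C2–C10 bridge holds C9 on the face of the cyclohexene that carries C2 at (1R)-C1, the hydrogen lying near the ring plane beside the carboxyl is the one removed, and oxygen takes its place, which should give (10R). The step needs site selectivity for C10–H over the allylic hydrogens at C3, C5, C6, C9 and C13, which the cis arrangement of C10 and C18 across the ring alkene secures since no other C–H is within 1,5-reach, and it needs the alkenes to be spared, which is expected because intramolecular hydrogen transfer outruns radical addition, no free oxidant is present and 390 nm light does not excite alkene complexes of monovalent copper.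

Step 15
Reactants: 23 (1R,6S,7E,10R)-6-{[tert-butyl(dimethyl)silyl]oxy}-10-hydroxy-8,15,15-trimethyl-4-methylidenebicyclo[9.3.1]pentadeca-7,11-diene-12-carboxylic acid 10-lactone
Product: 24 (1R,6S,7E,10R)-6,10-dihydroxy-8,15,15-trimethyl-4-methylidenebicyclo[9.3.1]pentadeca-7,11-diene-12-carboxylic acid 10-lactone
Conditions: HF·pyridine, pyridine/THF, 0 °C to rt
Reagents that add atoms: none
Why: Desilylation with buffered HF·pyridine should spare the base-sensitive γ-position of the butenolide and the exocyclic alkene.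

Step 16
Reactants: 24 (1R,6S,7E,10R)-6,10-dihydroxy-8,15,15-trimethyl-4-methylidenebicyclo[9.3.1]pentadeca-7,11-diene-12-carboxylic acid 10-lactone
Product: 25 (1R,6S,7E,10R)-6-acetoxy-10-hydroxy-8,15,15-trimethyl-4-methylidenebicyclo[9.3.1]pentadeca-7,11-diene-12-carboxylic acid 10-lactone (CNP0289913.1)
Conditions: Ac2O, pyridine, DMAP (cat.), CH2Cl2, 0 °C to rt
Reagents that add atoms: acetic anhydride, CC(=O)OC(C)=O
Why: DMAP-catalysed acetylation of the secondary allylic alcohol proceeds with retention at C6 and should give the target.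

**Compound list**

1 | methyl hex-5-enoate | C=CCCCC(=O)OC | starting material
2 | allyl methyl carbonate | C=CCOC(=O)OC | starting material
3 | methyl (5E)-7-[(methoxycarbonyl)oxy]hept-5-enoate | COC(=O)CCC/C=C/COC(=O)OC | intermediate
4 | [(1-methoxy-2-methylprop-1-en-1-yl)oxy]trimethylsilane | COC(O[Si](C)(C)C)=C(C)C | starting material
5 | dimethyl (3S)-3-ethenyl-2,2-dimethylheptanedioate | C=C[C@@H](C(C)(C)C(=O)OC)CCCC(=O)OC | intermediate
6 | methyl (4S)-4-ethenyl-3,3-dimethyl-2-oxocyclohexane-1-carboxylate (C1 epimers and enol) | C=C[C@@H]1CCC(C(=O)OC)C(=O)C1(C)C | intermediate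
7 | methyl (4S)-4-ethenyl-3,3-dimethyl-2-{[(trifluoromethyl)sulfonyl]oxy}cyclohex-1-ene-1-carboxylate | C=C[C@@H]1CCC(C(=O)OC)=C(OS(=O)(=O)C(F)(F)F)C1(C)C | intermediate
8 | (2E)-3-methylpent-2-en-4-yn-1-ol | C#C/C(C)=C/CO | starting material
9 | (2E)-3-methylpenta-2,4-dien-1-ol | C=C/C(C)=C/CO | intermediate
10 | (2E)-3-methylpenta-2,4-dienal | C=C/C(C)=C/C=O | intermediate
11 | 2,3-dichloroprop-1-ene | C=C(Cl)CCl | starting material
12 | (2-chloroprop-2-en-1-yl)zinc chloride | C=C(Cl)C[Zn]Cl | intermediate
13 | rac-(5E)-2-chloro-6-methylocta-1,5,7-trien-4-ol | C=C(Cl)CC(O)/C=C(C)/C=C | intermediate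
14 | (5E)-2-chloro-6-methylocta-1,5,7-trien-4-one | C=C(Cl)CC(=O)/C=C(C)/C=C | intermediate
15 | (4S,5E)-2-chloro-6-methylocta-1,5,7-trien-4-ol | C=C(Cl)C[C@H](O)/C=C(C)/C=C | intermediate
16 | tert-butyl{[(4S,5E)-2-chloro-6-methylocta-1,5,7-trien-4-yl]oxy}dimethylsilane | C=C(Cl)C[C@H](O[Si](C)(C)C(C)(C)C)/C=C(C)/C=C | intermediate
17 | 9-[(3E,5S)-5-{[tert-butyl(dimethyl)silyl]oxy}-7-chloro-3-methylocta-3,7-dien-1-yl]-9-borabicyclo[3.3.1]nonane | C=C(Cl)C[C@H](O[Si](C)(C)C(C)(C)C)/C=C(C)/CCB1C2CCCC1CCC2 | intermediate
18 | methyl (4S)-2-[(3E,5S)-5-{[tert-butyl(dimethyl)silyl]oxy}-7-chloro-3-methylocta-3,7-dien-1-yl]-4-ethenyl-3,3-dimethylcyclohex-1-ene-1-carboxylate | C=C[C@@H]1CCC(C(=O)OC)=C(CC/C(C)=C/[C@@H](O[Si](C)(C)C(C)(C)C)CC(Cl)=C)C1(C)C | intermediate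
19 | methyl (4R)-4-[2-(9-borabicyclo[3.3.1]nonan-9-yl)ethyl]-2-[(3E,5S)-5-{[tert-butyl(dimethyl)silyl]oxy}-7-chloro-3-methylocta-3,7-dien-1-yl]-3,3-dimethylcyclohex-1-ene-1-carboxylate | B1(C2CCCC1CCC2)CC[C@@H]3CCC(C(=O)OC)=C(CC/C(C)=C/[C@@H](O[Si](C)(C)C(C)(C)C)CC(Cl)=C)C3(C)C | intermediate
20 | methyl (1R,6S,7E)-6-{[tert-butyl(dimethyl)silyl]oxy}-8,15,15-trimethyl-4-methylidenebicyclo[9.3.1]pentadeca-7,11-diene-12-carboxylate | C=C1CC[C@@H]2CCC(C(=O)OC)=C(CC/C(C)=C/[C@@H](O[Si](C)(C)C(C)(C)C)C1)C2(C)C | intermediate
21 | (1R,6S,7E)-6-{[tert-butyl(dimethyl)silyl]oxy}-8,15,15-trimethyl-4-methylidenebicyclo[9.3.1]pentadeca-7,11-diene-12-carboxylic acid | C=C1CC[C@@H]2CCC(C(=O)O)=C(CC/C(C)=C/[C@@H](O[Si](C)(C)C(C)(C)C)C1)C2(C)C | intermediate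
22 | copper carboxylate of 21, RCO2Cu(OTf) | C=C1CC[C@@H]2CCC(C(=O)[O-])=C(CC/C(C)=C/[C@@H](O[Si](C)(C)C(C)(C)C)C1)C2(C)C.[Cu+2].[O-]S(=O)(=O)C(F)(F)F | intermediate
23 | (1R,6S,7E,10R)-6-{[tert-butyl(dimethyl)silyl]oxy}-10-hydroxy-8,15,15-trimethyl-4-methylidenebicyclo[9.3.1]pentadeca-7,11-diene-12-carboxylic acid 10-lactone | C=C1CC[C@@H]2CCC3=C([C@@H](C/C(C)=C/[C@@H](O[Si](C)(C)C(C)(C)C)C1)OC3=O)C2(C)C | intermediate
24 | (1R,6S,7E,10R)-6,10-dihydroxy-8,15,15-trimethyl-4-methylidenebicyclo[9.3.1]pentadeca-7,11-diene-12-carboxylic acid 10-lactone | C=C1CC[C@@H]2CCC3=C([C@@H](C/C(C)=C/[C@@H](O)C1)OC3=O)C2(C)C | intermediate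
25 | (1R,6S,7E,10R)-6-acetoxy-10-hydroxy-8,15,15-trimethyl-4-methylidenebicyclo[9.3.1]pentadeca-7,11-diene-12-carboxylic acid 10-lactone (CNP0289913.1) | C=C1CC[C@@H]2CCC3=C([C@@H](C/C(C)=C/[C@@H](OC(C)=O)C1)OC3=O)C2(C)C | target

**Step count**

Total: 16 steps. Longest linear sequence: 12 steps (8 to 25, steps 5–16); the ring fragment 7 is made in 4 steps (steps 1–4) and joins at step 11.

**Steps most likely to fail**

1. Step 14 (Proposed new method). The acyloxyl radical may lose CO2 or add to the C7=C8 alkene before it abstracts hydrogen. The C10 radical may lose a proton from C9 (desaturation to a triene acid) instead of forming the C–O bond. The copper triflate may also cleave the silyl ether as a Lewis acid. Fallback, from 20 to 23 by known polar chemistry (step 13 is then not needed): γ-deprotonation of 20 at C10 with LDA/DMPU at −78 °C and trapping with TMSCl should give the silyl ketene acetal F1. NBS at −78 °C should brominate its vinylogous position to the 10-bromo ester F2. Heating F2 in toluene should let the ester carbonyl oxygen displace bromide at C10 with loss of bromomethane and give 23; DBU then equilibrates C10 through the furanolate toward the (10R) isomer that the macrocycle favours.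

2. Step 12. Oxidative addition into the alkenyl chloride may be slow, so that protodeboronation of 19 or intermolecular coupling to oligomers overtakes ring closure. Fallback, from 18 to 20 with zinc in place of boron in the ring-closing step: 18 is hydroborated as before and the borane 19 is oxidised with NaBO3·4H2O to the primary alcohol F3. I2, PPh3 and imidazole should give the iodide F4. Zn dust and LiCl in THF should insert to the alkylzinc iodide F5, which is closed by intramolecular Negishi coupling (Pd(OAc)2, SPhos, THF/NMP, syringe-pump addition) to 20; transmetalation from zinc needs no aqueous base.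

3. Step 11. Oxidative addition and transmetalation may be sluggish at the tetrasubstituted triflate next to the quaternary C15, so that hydrolysis of the triflate by the aqueous base or hydroboration of the ring vinyl group by leftover borane competes. Fallback, from 16 and 7 to 23, with the C10–C11 bond made by carbonyl addition and the lactone closed by acyl substitution (steps 12–14 are replaced): borane 17 is oxidised with NaBO3·4H2O to the alcohol F6, and Dess–Martin periodinane gives the β,γ-unsaturated aldehyde F7, used at once. Nozaki–Hiyama–Kishi coupling of F7 with 7 (CrCl2, NiCl2 cat., DMF) should join C10 to C11, and the chromium alkoxide should close onto the neighbouring methyl ester to give the butenolide F8 as C10 epimers. 9-BBN then gives the borane F9, and the Pd(OAc)2/SPhos/K3PO4 macrocyclisation of step 12 should give 23, the base equilibrating C10 toward the (10R) macrocycle.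

**Further compounds**

F1 | step 14 | (1R,6S,7E)-6-{[tert-butyl(dimethyl)silyl]oxy}-12-[methoxy(trimethylsilyloxy)methylidene]-8,15,15-trimethyl-4-methylidenebicyclo[9.3.1]pentadeca-7,10-diene | C=C1CC[C@@H]2CCC(=C(OC)O[Si](C)(C)C)C(=CC/C(C)=C/[C@@H](O[Si](C)(C)C(C)(C)C)C1)C2(C)C
F2 | step 14 | methyl (1R,6S,7E)-10-bromo-6-{[tert-butyl(dimethyl)silyl]oxy}-8,15,15-trimethyl-4-methylidenebicyclo[9.3.1]pentadeca-7,11-diene-12-carboxylate (C10 epimers) | C=C1CC[C@@H]2CCC(C(=O)OC)=C(C(Br)C/C(C)=C/[C@@H](O[Si](C)(C)C(C)(C)C)C1)C2(C)C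
F3 | step 12 | methyl (4S)-2-[(3E,5S)-5-{[tert-butyl(dimethyl)silyl]oxy}-7-chloro-3-methylocta-3,7-dien-1-yl]-4-(2-hydroxyethyl)-3,3-dimethylcyclohex-1-ene-1-carboxylate | OCC[C@@H]1CCC(C(=O)OC)=C(CC/C(C)=C/[C@@H](O[Si](C)(C)C(C)(C)C)CC(Cl)=C)C1(C)C
F4 | step 12 | methyl (4S)-2-[(3E,5S)-5-{[tert-butyl(dimethyl)silyl]oxy}-7-chloro-3-methylocta-3,7-dien-1-yl]-4-(2-iodoethyl)-3,3-dimethylcyclohex-1-ene-1-carboxylate | ICC[C@@H]1CCC(C(=O)OC)=C(CC/C(C)=C/[C@@H](O[Si](C)(C)C(C)(C)C)CC(Cl)=C)C1(C)C
F5 | step 12 | alkylzinc iodide of F4 (CH2CH2ZnI in place of CH2CH2I) | I[Zn]CC[C@@H]1CCC(C(=O)OC)=C(CC/C(C)=C/[C@@H](O[Si](C)(C)C(C)(C)C)CC(Cl)=C)C1(C)C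
F6 | step 11 | (3E,5S)-5-{[tert-butyl(dimethyl)silyl]oxy}-7-chloro-3-methylocta-3,7-dien-1-ol | OCC/C(C)=C/[C@@H](O[Si](C)(C)C(C)(C)C)CC(Cl)=C
F7 | step 11 | (3E,5S)-5-{[tert-butyl(dimethyl)silyl]oxy}-7-chloro-3-methylocta-3,7-dienal | O=CC/C(C)=C/[C@@H](O[Si](C)(C)C(C)(C)C)CC(Cl)=C
F8 | step 11 | (5S)-3-[(2E,4S)-4-{[tert-butyl(dimethyl)silyl]oxy}-6-chloro-2-methylhepta-2,6-dien-1-yl]-5-ethenyl-4,4-dimethyl-4,5,6,7-tetrahydro-2-benzofuran-1(3H)-one (C3 epimers) | C=C[C@@H]1CCC2=C(C(C/C(C)=C/[C@@H](O[Si](C)(C)C(C)(C)C)CC(Cl)=C)OC2=O)C1(C)C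
F9 | step 11 | B-alkyl-9-BBN adduct of F8 (CH2CH2-9-BBN in place of the ethenyl group) | B1(C2CCCC1CCC2)CC[C@@H]3CCC4=C(C(C/C(C)=C/[C@@H](O[Si](C)(C)C(C)(C)C)CC(Cl)=C)OC4=O)C3(C)C
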